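The earlier runs and the new flask were generated by integration with made-up constants, noise included.

Compare the flask with theta first: theta carries 0.025 M of starting material against 0.050 M in the flask, while both nucleophiles stand at the same charges.

in all of them: second nucleophile 0.125 M
- alpha: starting material 0.050 M; first nucleophile 0.10 M; run made earlier
- zeta: starting material 0.050 M; first nucleophile 0.17 M; run made earlier
- theta: starting material 0.025 M; first nucleophile 0.075 M; run made earlier
- flask: starting material 0.050 M; first nucleophile 0.0750 M; time 15 d

- alpha (time / d: target / %, other capture product / %): 2.08: 12.9, 26.2; 5.00: 6.3, 34.9; 10.0: 0, 35.4; 15.0: 0, 36.6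
- zeta (time / d: target / %, other capture product / %): 2.08: 12.2, 22.5; 5.00: 3.9, 27.4; 10.0: 0, 27.3; 15.0: 0, 29.4
- theta (time / d: target / %, other capture product / %): 2.08: 14.0, 30.2; 5.00: 4.5, 36.7; 10.0: 0, 39.9; 15.0: 0, 40.0

(readings scatter by 1 percentage point)

- ratio of target to other capture product at 3.0 h
- ratio of target to other capture product at 15 d
- which of target and other capture product there is more of at 15 d



I assume that the starting material gives one short-lived intermediate, held at quasi-steady state, for which both nucleophiles compete while it also falls away unimolecularly. The split of that intermediate then follows the nucleophile concentrations, with which the flask and theta start alike, so I expect the flask to end like theta, whose late readings of other capture product average 40.0% of the charge.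

Zeta, with more first nucleophile, averages 28.3%. On my assumption the inverse of this fraction rises in a straight line with the first nucleophile, and between theta and zeta its slope is 10.8 M⁻¹. That slope times the flask's charge of first nucleophile gives 0.809, my capture ratio: target made per other capture product made, a selectivity factor taken at the charged concentrations. I commit to this value for the ratio at 3.0 h, early against theta's fall of target between 2.08 d and 10.0 d. Theta's target reads 0% by 10.0 d, so at 15 d I expect a ratio near zero, with other capture product ahead.

The forecast gives 1.3 at 3.0 h, 0 at 15 d, and other capture product ahead, from a “kinetic ratio near 1.4–1.7, only weakly dependent on first nucleophile”. My early value is lower.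

The flask gives 0.840 at 3.0 h and 0.00648 at 15 d, with other capture product ahead, 39.8% against 0.258%.

    starting material → intermediate (k = 0.0290 h⁻¹)
    first nucleophile + intermediate → target (k = 8.40 M⁻¹ h⁻¹)
    second nucleophile + intermediate → other capture product (k = 5.80 M⁻¹ h⁻¹)
    intermediate → solvolysis product (k = 0.480 h⁻¹)
    first nucleophile → decomposition product (k = 1.60 × 10⁻⁵ h⁻¹)
    first nucleophile + target → over-reaction product (k = 0.330 M⁻¹ h⁻¹)

The capture ratio of 0.809 describes the flask's early ratio of 0.840. In the run of the flask without the reaction of first nucleophile with target, the ratio at 15 d stands at 0.837 instead of 0.00648, so that reaction has the largest single effect on this ratio. For a neighbouring flask with 0.075 M of second nucleophile, the capture ratio scales to 1.35; the computed ratio there at 3.0 h is 1.40.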